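## Analysis of the target

Target 15 is a flavonol 3-O-sulfate, 6-hydroxykaempferol 3-O-sulfate. It is a 4H-chromen-4-one in which benzo ring A is fused to pyranone ring C through C4a and C8a, with a 4-hydroxyphenyl ring B on C2, free hydroxyls on C5, C6 and C7, and a hydrogen sulfate ester on the oxygen of C3. There is no stereocentre, so the problem is one of regiochemistry and of telling five oxygens apart.

The sulfate monoester is the most fragile group. It sits on an enol-like, hydrogen-bonded hydroxyl and is lost under protic or Lewis acid, so it must come late, and the phenol protection must come off under neutral conditions. That points to benzyl ethers and hydrogenolysis.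

The 5,6,7-trihydroxy ring A is a pyrogallol-type arene that air oxidises in base. In hot acid a 5-hydroxyflavone of this kind can open and reclose on the other ortho oxygen (Wessely–Moser isomerisation), so harsh dealkylation is excluded on that ground as well.

Classical routes to such a ring A start from an acetophenone with oxygen on both carbons ortho to the acyl group, and one of the two must be singled out to become O1. The strategy rests on a different reading of ring A: with C5, C6 and C7 oxygenated, C8a is the only carbon ortho to C4a that bears hydrogen, and it lies para to the C6 oxygen. O1 can therefore come from the side chain and be joined to C8a by oxidising that C–H bond, while gallacetophenone 1 supplies O5, O6 and O7 already in place.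

## Retrosynthetic reasoning

**Target 15 from sodium sulfate 13.** The four phenols are unmasked last by cutting the four O–benzyl bonds. The forward step is a hydrogenolysis that must leave the S–O bonds and the C2=C3 bond alone. It gives the sodium salt 14, and the free acid 15 is liberated only in the work-up, because the acid form is the least stable form of the molecule.

**Sodium sulfate 13 from flavonol 10 and sulfur trioxide–pyridine complex 11.** The O3–S bond is cut. O3 is the one oxygen that must stay esterified, and in 10 it is the only free hydroxyl, so the sulfation is a question of reactivity and not of selectivity.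

**Flavonol 10 from benzoate 9.** The acyl C–O bond of the benzoate on O3 is cut. This is the one ester among four ethers, so methoxide can remove it without touching the rest. The same benzoate is what carries O3 through the oxidative ring closure.

**Benzoate 9 from acyloxy diketone 8 (key disconnection).** The O1–C8a bond is cut, which opens ring C. Cutting here, and not at O1–C2 as in a cyclodehydration, means ring A needs no oxygen at C8a beforehand; the question of which ortho oxygen becomes O1 does not arise. The forward reaction must remove two electrons and two protons from 8 and join the C2 oxygen to the one ortho C–H of ring A, without harming the benzyl ethers.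

**Acyloxy diketone 8 from diketone 5 and dibenzoyl peroxide 6.** The C3–O bond is cut. The central carbon of a 1,3-diketone is its most nucleophilic site, so an electrophilic oxygen source installs O3 already acylated, in one step and at the right carbon.

**Diketone 5 from ketone 3 and methyl 4-(benzyloxy)benzoate 4.** The C2–C3 bond is cut. This splits the carbon skeleton into a methyl ketone that holds ring A with C4 and C3, and a non-enolisable ester that holds C2 and ring B. The forward Claisen condensation has only one possible direction.

**Ketone 3 from gallacetophenone 1 and benzyl bromide 2.** The three O–benzyl bonds of ring A are cut. Gallacetophenone 1 already has the acyl group and the three contiguous oxygens in the required arrangement, with the single free ortho position that becomes C8a.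

## Alternatives that were turned down

**Alternative 1:** C4 is taken from carbon monoxide, and both of its bonds, C4a–C4 and C3–C4, are made at once.

- Key step: the aryl iodide A2 (1,2,3-tris(benzyloxy)-4-iodo-5-(methoxymethoxy)benzene), carbon monoxide and the enolate of the α-alkoxy ketone A3 (1-[4-(benzyloxy)phenyl]-2-(methoxymethoxy)ethan-1-one) would be joined with Pd(dba)2 (zerovalent palladium), 4,5-bis(diphenylphosphino)-9,9-dimethylxanthene and Cs2CO3. The product is the open-chain diketone A1; no ring closes. Acid would then remove both methoxymethyl groups and cyclodehydrate A1 to flavonol 10.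
- For it: carbonylative α-arylation of ketones is a known reaction class. No oxidant comes near the benzyl ethers, the position of O1 is fixed by the iodide, and O3 arrives without a separate oxygenation. On reliability of the key step it is stronger than the chosen route.
- Against it: A2 is a pentasubstituted arene with iodine between two oxygens. It has to be made in several steps from a phenol in which O1 is already set apart from three benzyloxy groups, so the differentiation problem is moved into the starting material, not removed. Oxidative addition and acyl transfer at a doubly ortho-substituted iodide are slow, which invites direct arylation without carbon monoxide. The enolate of A3 is hindered, and A1 is prone to retro-Claisen cleavage under the basic conditions.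
- Comparison: counting the preparation of A2 and A3, flavonol 10 would take more than the five steps of the chosen route. In exchange for a less secure key step, the chosen strategy offers a short linear access in which all ring A oxygens come from gallacetophenone 1.

**Alternative 2:** ring C is closed at the C3–C4 bond at the chromanone oxidation level and aromatised afterwards.

- Key step: the dialdehyde A5 (racemic 2,3,4-tris(benzyloxy)-6-{1-[4-(benzyloxy)phenyl]-2-oxoethoxy}benzaldehyde) would undergo an intramolecular benzoin reaction with 3-ethyl-5-(2-hydroxyethyl)-4-methylthiazolium bromide and 1,8-diazabicyclo[5.4.0]undec-7-ene. The aromatic formyl group acts as the acyl anion equivalent and adds to the aliphatic one, giving the racemic trans-3-hydroxychroman-4-one A4, which would then be dehydrogenated to 10.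
- For it: carbene-catalysed closure to chroman-4-ones is known, and the conditions are mild and metal-free. The 3-hydroxyl appears free and already distinct from the phenols, so no ester has to be removed. Its ring closure is the safer one.
- Against it: A5 again needs a ring A salicylaldehyde in which O1 is set apart from O5. It also contains an α-aryl-α-aryloxy acetaldehyde that enolises easily and can expel the phenoxide. The catalyst must take the aromatic aldehyde as donor although the aliphatic one is the more reactive in both roles. Two stereocentres (C2 and C3) are made under trans control only to be erased, and the extra dehydrogenation must be run on a molecule with four benzyl ethers.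
- Comparison: the chosen route reaches the aromatic pyranone in the ring-closing step itself, needs no stereocontrol, and is shorter overall.

**Alternative 3:** ring A is built onto a preformed pyranone.

- Key step: the chlorocyclobutenone A7 (racemic 2,3-bis(benzyloxy)-4-chlorocyclobut-2-en-1-one) and the stannane A8 (2-[4-(benzyloxy)phenyl]-3-(methoxymethoxy)-6-(tributylstannyl)-4H-pyran-4-one) would be coupled with Pd2(dba)3 (zerovalent palladium) and tri(2-furyl)phosphine to form C8–C8a. On warming, the four-membered ring would open to a dienylketene whose electrocyclisation makes C4a–C5 and, after tautomerisation, gives ring A as the 5-phenol A6.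
- For it: the ring A pattern follows from the connectivity of the partners and cannot be scrambled. The cascade is a known way to heavily oxygenated phenols, and the 5-hydroxyl comes out free. On regiochemical certainty it is at least as good as the chosen route, and it needs no unprecedented step.
- Against it: it builds from a squaric acid derivative a ring that gallacetophenone 1 offers ready-made. Both partners need multistep syntheses; A8 is itself a 2-aryl-3-alkoxy-4-pyranone that must be made and stannylated at C6, so ring C has to be constructed anyway. Stoichiometric tin is involved. In the end game the 3-hydroxyl would have to be sulfated next to a free 5-hydroxyl.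
- Comparison: the step count would be well above the seven of the chosen route, whose strength is that ring A is bought and only one bond has to be made to it.

Key step: step 4

Assumption: the target is wanted as the free hydrogen sulfate that is drawn; the sulfate is carried as its sodium salt and protonated only in the last work-up.

## Route

Step 1
Reactants: 1 gallacetophenone (1-(2,3,4-trihydroxyphenyl)ethan-1-one); 2 benzyl bromide
Product: 3 1-[2,3,4-tris(benzyloxy)phenyl]ethan-1-one
Conditions: BnBr (3.6 equiv), K2CO3 (4 equiv), KI (cat.), DMF, 70 °C, N2
Reagents that add atoms: benzyl bromide, BrCc1ccccc1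
Why: Williamson O-alkylation of the three phenoxides; the chelated 2-hydroxyl is the slowest and is driven by excess bromide, iodide catalysis and heat, and carbonate does not alkylate the ketone α-carbon.

Step 2
Reactants: 3 1-[2,3,4-tris(benzyloxy)phenyl]ethan-1-one; 4 methyl 4-(benzyloxy)benzoate
Product: 5 1-[4-(benzyloxy)phenyl]-3-[2,3,4-tris(benzyloxy)phenyl]propane-1,3-dione (drawn as the diketone; expected to exist mainly as the chelated enol)
Conditions: NaH (2.5 equiv), THF, 65 °C; aq. HCl work-up
Reagents that add atoms: methyl 4-(benzyloxy)benzoate, COC(=O)c1ccc(OCc2ccccc2)cc1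
Why: Crossed Claisen condensation: the sodium enolate of the methyl ketone acylates on the non-enolisable ester, and deprotonation of the 1,3-diketone as it forms drives the equilibrium; benzyl ethers are inert to NaH.

Step 3
Reactants: 5 1-[4-(benzyloxy)phenyl]-3-[2,3,4-tris(benzyloxy)phenyl]propane-1,3-dione; 6 dibenzoyl peroxide
Product: 8 1-[4-(benzyloxy)phenyl]-1,3-dioxo-3-[2,3,4-tris(benzyloxy)phenyl]propan-2-yl benzoate (racemic), via sodium diketonate 7 (not isolated)
Conditions: NaH (1.05 equiv), THF, 0 °C; then (PhCO2)2 (1.05 equiv), 0 °C to rt; cold dil. HCl work-up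
Reagents that add atoms: dibenzoyl peroxide, O=C(OOC(=O)c1ccccc1)c1ccccc1
Why: Electrophilic α-benzoyloxylation of a β-diketone enolate with a diacyl peroxide: the central carbon attacks a peroxide oxygen and benzoate leaves. One equivalent each of base and peroxide should stop the reaction at the monoacyloxy stage; the new centre is racemic and enolisable, which is of no consequence because it becomes trigonal in step 4.

Step 4
Reactants: 8 1-[4-(benzyloxy)phenyl]-1,3-dioxo-3-[2,3,4-tris(benzyloxy)phenyl]propan-2-yl benzoate
Product: 9 5,6,7-tris(benzyloxy)-2-[4-(benzyloxy)phenyl]-4-oxo-4H-chromen-3-yl benzoate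
Conditions: PhI(OCOCF3)2 (1.1 equiv), (CF3)2CHOH/CH2Cl2 (4:1), 0.01 M, 0 °C
Reagents that add atoms: none
Why: Proposed new method: PhI(OCOCF3)2 (trivalent iodine) in hexafluoroisopropanol should take one electron from ring A of 8, the only arene in the molecule with three donor oxygens, and the fluorinated alcohol should keep the resulting radical cation alive long enough to be trapped. The oxygen on C2, either as the enol hydroxyl of the chelated cis-enol or as the carbonyl oxygen of the diketo tautomer, sits four atoms from C8a and adds there; transfer of the second electron to iodine leaves an arenium ion whose charge rests on the para C6 benzyloxy group as an oxocarbenium ion, and loss of the C8a proton and of the proton on O1 or C3 gives the 4H-chromen-4-one 9. The closest known reaction types are the oxidative C–H/O–H cyclisations of 4-hydroxy-3-arylcoumarins to coumestans and of 2-arylphenols to dibenzofurans, together with radical-cation couplings of phenol ethers under trivalent iodine in fluorinated alcohols; closure of a pyranone by a 1,3-diketone oxygen onto a non-phenolic arene has not been shown. Ring C closes in the six-membered mode onto a trigonal arene carbon (6-exo-trig when counted on the C8–C8a π bond). No stereocentre is formed, and the racemic centre C3 of 8 becomes trigonal. The step needs selectivity between the two arenes and between the positions of ring A: ring B has one oxygen and its ortho carbons are meta to it; C8 is the most nucleophilic carbon of ring A but the tether cannot span it; ipso attack at C4a would give a strained spiro furanone with charge next to the acyl carbon; ipso attack at C5 cannot end in proton loss; so C8a, the one ortho carbon that bears hydrogen, is where the sequence can finish. The benzoate on C3 blocks oxidation at the enol carbon, and its own carbonyl oxygen could reach C8a only through a seven-membered ring.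

Step 5
Reactants: 9 5,6,7-tris(benzyloxy)-2-[4-(benzyloxy)phenyl]-4-oxo-4H-chromen-3-yl benzoate
Product: 10 5,6,7-tris(benzyloxy)-2-[4-(benzyloxy)phenyl]-3-hydroxy-4H-chromen-4-one
Conditions: K2CO3 (1.5 equiv), MeOH/THF (1:1), 0 °C to rt; then dil. HCl to pH 5
Reagents that add atoms: none
Why: Transesterification of an enol-type benzoate by methoxide generated from K2CO3 in methanol; the flavonolate is a good leaving group, and the benzyl ethers and the pyranone are inert at this temperature.

Step 6
Reactants: 10 5,6,7-tris(benzyloxy)-2-[4-(benzyloxy)phenyl]-3-hydroxy-4H-chromen-4-one; 11 sulfur trioxide–pyridine complex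
Product: 13 sodium 5,6,7-tris(benzyloxy)-2-[4-(benzyloxy)phenyl]-4-oxo-4H-chromen-3-yl sulfate, via pyridinium sulfate monoester 12 (not isolated)
Conditions: SO3·pyridine (5 equiv), pyridine, 50 °C; then aq. NaHCO3, 0 °C; Sephadex LH-20 (MeOH)
Reagents that add atoms: sulfur trioxide–pyridine complex, [O-]S(=O)(=O)[n+]1ccccc1; sodium hydrogen carbonate, [Na+].OC([O-])=O
Why: O-sulfation of a hydroxyl with a sulfur trioxide–amine complex; the 3-hydroxyl is the only free hydroxyl of 10, so excess reagent and warming can be used against its hydrogen bond to the C4 carbonyl. Exchanging pyridinium for sodium gives a salt that should be stable on storage and removes a nitrogen base that slows O-debenzylation on palladium.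

Step 7
Reactants: 13 sodium 5,6,7-tris(benzyloxy)-2-[4-(benzyloxy)phenyl]-4-oxo-4H-chromen-3-yl sulfate
Product: 15 5,6,7-trihydroxy-2-(4-hydroxyphenyl)-4-oxo-4H-chromen-3-yl hydrogen sulfate, via sodium 3-sulfate salt 14 (not isolated)
Conditions: H2 (1 atm), 10% Pd/C, THF/MeOH/H2O, rt; filter under Ar; then HCl (1.0 equiv), 0 °C; C18 desalting (H2O/MeCN), freeze-dry
Reagents that add atoms: none
Why: Hydrogenolysis of benzyl aryl ethers on Pd/C under neutral conditions, which aryl sulfate salts and the flavone C2=C3 bond normally survive. One equivalent of acid in the cold then protonates the sulfate, and quick desalting and freeze-drying should limit acid-catalysed solvolysis.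

## Compound list

1 | gallacetophenone (1-(2,3,4-trihydroxyphenyl)ethan-1-one) | CC(=O)c1ccc(O)c(O)c1O | starting material
2 | benzyl bromide | BrCc1ccccc1 | starting material
3 | 1-[2,3,4-tris(benzyloxy)phenyl]ethan-1-one | CC(=O)c1ccc(OCc2ccccc2)c(OCc2ccccc2)c1OCc1ccccc1 | intermediate
4 | methyl 4-(benzyloxy)benzoate | COC(=O)c1ccc(OCc2ccccc2)cc1 | starting material
5 | 1-[4-(benzyloxy)phenyl]-3-[2,3,4-tris(benzyloxy)phenyl]propane-1,3-dione | O=C(CC(=O)c1ccc(OCc2ccccc2)cc1)c1ccc(OCc2ccccc2)c(OCc2ccccc2)c1OCc1ccccc1 | intermediate
6 | dibenzoyl peroxide | O=C(OOC(=O)c1ccccc1)c1ccccc1 | starting material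
7 | sodium diketonate of 5 (Z-enolate drawn; not isolated) | [Na+].[O-]/C(=C\C(=O)c1ccc(OCc2ccccc2)cc1)c1ccc(OCc2ccccc2)c(OCc2ccccc2)c1OCc1ccccc1 | intermediate
8 | 1-[4-(benzyloxy)phenyl]-1,3-dioxo-3-[2,3,4-tris(benzyloxy)phenyl]propan-2-yl benzoate (racemic) | O=C(c1ccc(OCc2ccccc2)c(OCc2ccccc2)c1OCc1ccccc1)C(OC(=O)c1ccccc1)C(=O)c1ccc(OCc2ccccc2)cc1 | intermediate
9 | 5,6,7-tris(benzyloxy)-2-[4-(benzyloxy)phenyl]-4-oxo-4H-chromen-3-yl benzoate | O=C(Oc1c(-c2ccc(OCc3ccccc3)cc2)oc2cc(OCc3ccccc3)c(OCc3ccccc3)c(OCc3ccccc3)c2c1=O)c1ccccc1 | intermediate
10 | 5,6,7-tris(benzyloxy)-2-[4-(benzyloxy)phenyl]-3-hydroxy-4H-chromen-4-one | O=c1c(O)c(-c2ccc(OCc3ccccc3)cc2)oc2cc(OCc3ccccc3)c(OCc3ccccc3)c(OCc3ccccc3)c12 | intermediate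
11 | sulfur trioxide–pyridine complex | [O-]S(=O)(=O)[n+]1ccccc1 | starting material
12 | pyridinium 5,6,7-tris(benzyloxy)-2-[4-(benzyloxy)phenyl]-4-oxo-4H-chromen-3-yl sulfate (not isolated) | O=c1c(OS(=O)(=O)[O-])c(-c2ccc(OCc3ccccc3)cc2)oc2cc(OCc3ccccc3)c(OCc3ccccc3)c(OCc3ccccc3)c12.c1cc[nH+]cc1 | intermediate
13 | sodium 5,6,7-tris(benzyloxy)-2-[4-(benzyloxy)phenyl]-4-oxo-4H-chromen-3-yl sulfate | O=c1c(OS(=O)(=O)[O-])c(-c2ccc(OCc3ccccc3)cc2)oc2cc(OCc3ccccc3)c(OCc3ccccc3)c(OCc3ccccc3)c12.[Na+] | intermediate
14 | sodium 5,6,7-trihydroxy-2-(4-hydroxyphenyl)-4-oxo-4H-chromen-3-yl sulfate (not isolated) | O=c1c(OS(=O)(=O)[O-])c(-c2ccc(O)cc2)oc2cc(O)c(O)c(O)c12.[Na+] | intermediate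
15 | 5,6,7-trihydroxy-2-(4-hydroxyphenyl)-4-oxo-4H-chromen-3-yl hydrogen sulfate | O=c1c(OS(=O)(=O)O)c(-c2ccc(O)cc2)oc2cc(O)c(O)c(O)c12 | target

## Step count and least certain steps

Total step count: 7. Longest linear sequence: 7 steps (1 to 15); compounds 2, 4, 6 and 11 are bought.

**Step 4 (key step, the one step beyond known chemistry).** Several things can go wrong.

- Electron transfer from ring A may be too slow, because the acyl group on C4a raises its oxidation potential. The oxidant could then engage the small enol fraction at C3, giving oxygenation there without cyclisation.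
- The product may be oxidised further at C8, since its ring A carries a fourth oxygen. This would show as coupling or as oxidative loss of a benzyl group.
- The trifluoroacetic acid that is released may cleave the 5-O-benzyl group next to the carbonyl.
- Ipso attack at C4a followed by an acyl shift would scramble the ring A pattern.

High dilution, low temperature, one equivalent of oxidant and, if needed, a solid hydrogen carbonate buffer are the first measures.

The fallback uses known chemistry and gives up the C–H oxidation. It sets out from benzyl bromide 2 together with purchased scutellarein F1, and comes back at 10, so step 5 is not needed. Scutellarein F1 would be perbenzylated (2, K2CO3, DMF, 80 °C, N2) to 5,6,7-tris(benzyloxy)-2-[4-(benzyloxy)phenyl]-4H-chromen-4-one F2. The C2=C3 bond of F2 would be epoxidised with dimethyldioxirane in acetone/CH2Cl2 at 0 °C to the racemic epoxide F3. A catalytic amount of p-toluenesulfonic acid would open F3 at C2 and, after loss of the C3 proton, give flavonol 10.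

**Step 3.** The enolate may attack a carbonyl carbon of the peroxide instead of oxygen (O- or C-benzoylation). The acyloxy diketone may also undergo retro-Claisen cleavage or acyl migration during a basic work-up. The fallback sets out from 5 and comes back at 8, replacing electrophilic oxygen by nucleophilic oxygen. Bromination of the central carbon with N-bromosuccinimide (CH2Cl2, 0 °C) would give the 2-bromo-1,3-diketone F4. Displacement of bromide with sodium benzoate in DMF at rt would then give 8.

**Step 6.** Sulfation of the 3-hydroxyl may be sluggish, because it is hydrogen-bonded to the C4 carbonyl and flanked by ring B. The monoester may also be lost by solvolysis during purification of a polar salt. The fallback sets out from 10 and comes back at 13, carrying the sulfate as a neutral diester that can be chromatographed on silica. Treatment of 10 with 2,2,2-trichloroethyl chlorosulfate, Et3N and 4-(dimethylamino)pyridine in THF would give the trichloroethyl sulfate diester F5. Reductive fragmentation with Zn dust and ammonium formate in MeOH would give the ammonium sulfate F6, and aqueous NaHCO3 would convert F6 into 13.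

**Step 7.** Debenzylation may stall on a catalyst inhibited by residual base or sulfur species. The sulfate may be solvolysed during the final acidification, or the pyrogallol ring A may be oxidised by air during handling. The fallback sets out from 10 and comes back at 14, reversing the order of the two operations. Hydrogenolysis of 10 (H2, Pd/C, THF/MeOH) would give 6-hydroxykaempferol F7. Carbodiimide-mediated sulfation (N,N'-dicyclohexylcarbodiimide, tetrabutylammonium hydrogen sulfate, pyridine, 4 °C), a method known to favour the 3-hydroxyl of flavonols, would give the tetrabutylammonium sulfate F8. The extra 6-hydroxyl makes this selectivity less certain than in the main route. Sodium acetate in MeOH would precipitate 14 from F8, which is then protonated as in step 7.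

## Further compounds

F1 | step 4 | scutellarein (5,6,7-trihydroxy-2-(4-hydroxyphenyl)-4H-chromen-4-one) | O=c1cc(-c2ccc(O)cc2)oc2cc(O)c(O)c(O)c12
F2 | step 4 | 5,6,7-tris(benzyloxy)-2-[4-(benzyloxy)phenyl]-4H-chromen-4-one | O=c1cc(-c2ccc(OCc3ccccc3)cc2)oc2cc(OCc3ccccc3)c(OCc3ccccc3)c(OCc3ccccc3)c12
F3 | step 4 | 4,5,6-tris(benzyloxy)-1a-[4-(benzyloxy)phenyl]-1a,7a-dihydro-7H-oxireno[2,3-b]chromen-7-one (2,3-epoxide of F2; racemic, cis-fused by necessity) | O=C1C2OC2(c2ccc(OCc3ccccc3)cc2)Oc2cc(OCc3ccccc3)c(OCc3ccccc3)c(OCc3ccccc3)c21
F4 | step 3 | 2-bromo-1-[4-(benzyloxy)phenyl]-3-[2,3,4-tris(benzyloxy)phenyl]propane-1,3-dione (racemic) | O=C(c1ccc(OCc2ccccc2)c(OCc2ccccc2)c1OCc1ccccc1)C(Br)C(=O)c1ccc(OCc2ccccc2)cc1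
F5 | step 6 | 5,6,7-tris(benzyloxy)-2-[4-(benzyloxy)phenyl]-4-oxo-4H-chromen-3-yl 2,2,2-trichloroethyl sulfate | O=c1c(OS(=O)(=O)OCC(Cl)(Cl)Cl)c(-c2ccc(OCc3ccccc3)cc2)oc2cc(OCc3ccccc3)c(OCc3ccccc3)c(OCc3ccccc3)c12
F6 | step 6 | ammonium 5,6,7-tris(benzyloxy)-2-[4-(benzyloxy)phenyl]-4-oxo-4H-chromen-3-yl sulfate | O=c1c(OS(=O)(=O)[O-])c(-c2ccc(OCc3ccccc3)cc2)oc2cc(OCc3ccccc3)c(OCc3ccccc3)c(OCc3ccccc3)c12.[NH4+]
F7 | step 7 | 3,5,6,7-tetrahydroxy-2-(4-hydroxyphenyl)-4H-chromen-4-one (6-hydroxykaempferol) | O=c1c(O)c(-c2ccc(O)cc2)oc2cc(O)c(O)c(O)c12
F8 | step 7 | tetrabutylammonium 5,6,7-trihydroxy-2-(4-hydroxyphenyl)-4-oxo-4H-chromen-3-yl sulfate | CCCC[N+](CCCC)(CCCC)CCCC.O=c1c(OS(=O)(=O)[O-])c(-c2ccc(O)cc2)oc2cc(O)c(O)c(O)c12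
A1 | alternative 1 | 1-[4-(benzyloxy)phenyl]-2-(methoxymethoxy)-3-[2,3,4-tris(benzyloxy)-6-(methoxymethoxy)phenyl]propane-1,3-dione (racemic) | COCOC(C(=O)c1ccc(OCc2ccccc2)cc1)C(=O)c1c(OCOC)cc(OCc2ccccc2)c(OCc2ccccc2)c1OCc1ccccc1
A2 | alternative 1 | 1,2,3-tris(benzyloxy)-4-iodo-5-(methoxymethoxy)benzene | COCOc1cc(OCc2ccccc2)c(OCc2ccccc2)c(OCc2ccccc2)c1I
A3 | alternative 1 | 1-[4-(benzyloxy)phenyl]-2-(methoxymethoxy)ethan-1-one | COCOCC(=O)c1ccc(OCc2ccccc2)cc1
A4 | alternative 2 | racemic trans-5,6,7-tris(benzyloxy)-2-[4-(benzyloxy)phenyl]-3-hydroxychroman-4-one ((2R,3R) enantiomer drawn) | O=C1c3c(O[C@H](c2ccc(OCc4ccccc4)cc2)[C@H]1O)cc(OCc2ccccc2)c(OCc2ccccc2)c3OCc1ccccc1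
A5 | alternative 2 | 2,3,4-tris(benzyloxy)-6-{1-[4-(benzyloxy)phenyl]-2-oxoethoxy}benzaldehyde (racemic) | O=CC(Oc1cc(OCc2ccccc2)c(OCc2ccccc2)c(OCc2ccccc2)c1C=O)c1ccc(OCc2ccccc2)cc1
A6 | alternative 3 | 6,7-bis(benzyloxy)-2-[4-(benzyloxy)phenyl]-5-hydroxy-3-(methoxymethoxy)-4H-chromen-4-one | COCOc1c(-c2ccc(OCc3ccccc3)cc2)oc2cc(OCc3ccccc3)c(OCc3ccccc3)c(O)c2c1=O
A7 | alternative 3 | 2,3-bis(benzyloxy)-4-chlorocyclobut-2-en-1-one (racemic) | O=C1C(Cl)C(OCc2ccccc2)=C1OCc1ccccc1
A8 | alternative 3 | 2-[4-(benzyloxy)phenyl]-3-(methoxymethoxy)-6-(tributylstannyl)-4H-pyran-4-one | CCCC[Sn](CCCC)(CCCC)c1cc(=O)c(OCOC)c(-c2ccc(OCc3ccccc3)cc2)o1
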